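The north and south-west runs differ in catalyst and in substrate, yet one ratio built on the fraction left comes out close in both. At 0.833 min, open intermediate divided by whatever is neither open intermediate nor target stands at 0.145 in north, 0.142 in south-east and 0.155 in south-west. Their mean, 0.147, is the open share.

| flask | substrate | reagent | capture agent | free catalyst | remark | time |
|---|---|---|---|---|---|---|
| north | 20 mM | 60 mM | 20 mM | 0.43 mM | run made earlier |  |
| south-east | 20 mM | 60 mM | 20 mM | 0.96 mM | run made earlier |  |
| south-west | 10 mM | 60 mM | 20 mM | 0.64 mM | run made earlier |  |
| flask | 20 mM | 60.0 mM | 20.0 mM | 0.64 mM |  | 30 min |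

| run | time / min | open intermediate / % | target / % |
|---|---|---|---|
| north | 0.167 | 10.3 | 1.0 |
| north | 0.833 | 11.8 | 6.7 |
| north | 4.00 | 8.2 | 32.7 |
| north | 20.0 | 0.2 | 81.1 |
| south-east | 0.167 | 12.8 | 2.1 |
| south-east | 0.833 | 10.5 | 15.3 |
| south-east | 4.00 | 3.6 | 63.5 |
| south-east | 20.0 | 0 | 91.1 |
| south-west | 0.167 | 12.0 | 1.3 |
| south-west | 0.833 | 11.4 | 15.0 |
| south-west | 4.00 | 4.6 | 62.4 |
| south-west | 20.0 | 0 | 90.0 |

(scatter of a reading: 0.3 percentage points)

- the numbers in the tables scatter by 0.3 percentage points (one standard deviation)

- time, not beyond 30 min, at which the flask holds most open intermediate
- the amount of open intermediate, in percent of the substrate charged, at that time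
- earliest time at which at least nineteen twentieths of that best amount are there, in min
- latest time at which they still are, in min

Two chemists dispute the new flask. The first gives each run one rise and one exponential fall, then reads between the runs: “Interpolating north and south-east at 20 mM substrate gives k ≈ 0.19/min at 0.64 mM”. That forecast puts the peak at 0.29 min with 12.5%, and the window from 0.17 min to 0.62 min, so open intermediate stays in the window for 0.330 min after the peak.

The second chemist says open intermediate rides on what is left. If the open share holds, open intermediate is 12.8% of whatever has not become target. Losing a twentieth of it then means target must gain about a twentieth of the charge, as long as target stays a small part of that charge. The rise of target between the second and third readings of north and south-east, taken per catalyst, averaged and scaled to the new flask, gives a rate, as a fraction of the charge, of 0.112 min⁻¹. So the fall to the window's edge should take 0.447 min. This view names no peak time.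

The simulated flask peaks at 0.403 min with 12.3%, and the window runs from 0.191 min to 0.828 min.

    substrate + free catalyst ⇌ free catalyst + open intermediate (K = 0.200, k = 79.1 M⁻¹ s⁻¹)
    free catalyst + open intermediate ⇌ catalyst intermediate (K = 2800 M⁻¹, k = 142 M⁻¹ s⁻¹)
    reagent + catalyst intermediate → free catalyst + target (k = 1.73 M⁻¹ s⁻¹)
    target → over-reaction product (k = 1.72 × 10⁻⁶ s⁻¹)
    open intermediate + capture agent → trapped intermediate (k = 0.209 M⁻¹ s⁻¹)

The fall took 0.425 min, closer to the second view's span than to the forecast's. With the target of the peak, 4.57%, the open share gives 12.2% in this flask, and the neighbour with a quarter of the substrate peaks at 12.3%. The exponential fall has its region in the late part of the flask, with free catalyst back at 97.8% of its charge by 15.0 min. At the charged concentrations, the forward step of open intermediate with free catalyst alone has a half-life of 0.13 min, against 2.8 min for its step with capture agent. At 2.71 min, the forward step to catalyst intermediate still uses open intermediate 8.9 times as fast as capture does.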